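**Plan**

Numbering used: ring C1 (bears the side chain), C2 (OH), C3 (angelate), C4 (methyl) and C5 (ring epoxide), C6 (CH2); side chain C7 (=CH2), C8 (angelate), C9, C10 and C11 (side-chain epoxide).
Retrosynthesis: the silyl group on O-2, the C10–C11 epoxide oxygen, the O-8 angelate and the C7–C8 bond (alkenyl bromide + 4-methylpent-3-enal) are removed in turn; the C2–O bond is traced back to a C2 acetyl group and the ring epoxide to a C4=C5 alkene; the cyclohexene is then cut at C6–C1 and C2–C3 into a C1–C2 enone and a C3–C6 dienyl angelate.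
Enabling feature: the C4–C5 epoxide is the oxidized footprint of a cyclohexene double bond opposite the C1–C2 edge, and the trans C1/C2, cis C2/C3 array with oxygen on C3 and methyl on C4 is the endo-adduct pattern of an (E)-alkene and a (1E)-1-acyloxy-2-methylbutadiene. The C2 oxygen is carried through the cycloaddition as an acetyl group, which activates the alkene, steers regiochemistry and endo approach, and is later exchanged for oxygen with retention.
Forward: 2-bromoacrolein gives the bromodienone; tiglaldehyde gives the dienyl angelate; a catalytic enantioselective Diels–Alder reaction builds the ring; one peracid step installs the ring epoxide and turns acetyl into acetate; the acetate is exchanged for a silyl ether; a chromium-mediated coupling joins the side chain at C7–C8; angeloylation, Shi epoxidation and desilylation finish.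
Stereochemistry: C1, C2, C3 from the cycloaddition (alkene geometry, endo rule, chiral catalyst); C4/C5 from epoxidation anti to the C3 angelate; C8 from the chiral chromium ligand; C10 from the Shi ketone; both (Z)-angelate units are brought in intact.

Key step: step 4

Assumption: the (S)-configured oxazaborolidinium in step 4 and the (R)-configured sulfonamide ligand in step 9 are assumed, from the usual binding models of these catalyst families, to give the configurations drawn; if either sense proved opposite, the mirror-image catalyst or ligand would be used without other change.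

**Route**

Step 1
Reactants: 1 acrolein (prop-2-enal)
Product: 3 2-bromoprop-2-enal, via 2,3-dibromopropanal 2 (not isolated)
Conditions: Br2, CH2Cl2, −78 °C; then Et3N, −78 → 0 °C
Reagents that add atoms: bromine, BrBr
Why: Bromine addition to the enal followed by amine-mediated loss of HBr from the α-bromo aldehyde (halogenation–dehydrohalogenation) is the standard entry to 2-bromoacrolein; no stereocenter is formed.

Step 2
Reactants: 3 2-bromoprop-2-enal; 4 1-(triphenylphosphoranylidene)propan-2-one
Product: 5 (3E)-5-bromohexa-3,5-dien-2-one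
Conditions: CH2Cl2, 0 °C → rt
Reagents that add atoms: none
Why: Wittig olefination with a stabilized acyl ylide should attack only the formyl group and give the (E)-enone.

Step 3
Reactants: 6 tiglaldehyde ((2E)-2-methylbut-2-enal); 7 angelic anhydride ((2Z)-2-methylbut-2-enoic anhydride)
Product: 9 (1E)-2-methylbuta-1,3-dien-1-yl (2Z)-2-methylbut-2-enoate, via potassium dienolate 8 (not isolated)
Conditions: KOtBu, THF, −78 °C; then 7, −78 → 0 °C
Reagents that add atoms: none
Why: γ-Deprotonation of the s-trans enal should give the extended (1E)-dienolate, whose oxygen is acylated by the anhydride (O-acylation of a dienolate) at low temperature without a nucleophilic catalyst, so the (Z)-angelate geometry should be kept.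

Step 4
Reactants: 5 (3E)-5-bromohexa-3,5-dien-2-one; 9 (1E)-2-methylbuta-1,3-dien-1-yl (2Z)-2-methylbut-2-enoate
Product: 10 (1R,5S,6R)-6-acetyl-5-(1-bromoethenyl)-2-methylcyclohex-2-en-1-yl (2Z)-2-methylbut-2-enoate
Conditions: (S)-o-tolyl-CBS oxazaborolidine·HNTf2 (20 mol %), CH2Cl2, −78 → −20 °C
Reagents that add atoms: none
Why: The protonated oxazaborolidine binds the acetyl oxygen of 5 and lowers the LUMO of its α,β double bond (C1=C2), and diene 9 adds in a concerted, asynchronous, normal-demand [4+2] cycloaddition; the closest known reaction type is the oxazaborolidinium-catalysed enantioselective Diels–Alder reaction of acyclic enones with 1-oxygenated dienes. The cyclohexene ring is closed in a single intermolecular suprafacial [4+2] event that forms C6–C1 and C2–C3 together and leaves the C4=C5 double bond for the later epoxide. The trans relation of C1 and C2 follows from the (E) geometry of the enone, the cis relation of the C2 acetyl and the C3 angelate from the endo position of the coordinated acetyl group under the (1E)-acyloxy diene, and the absolute sense from the catalyst, which should leave the Si face of the acetyl-bearing carbon open. The step needs regioselectivity, which the acyloxy oxygen should secure by making the unsubstituted terminus C6 the nucleophilic end that bonds to the β-carbon C1 (a stronger director than the opposing 2-methyl group), and site selectivity, which should hold because the Lewis acid activates most strongly the α,β bond next to the coordinated carbonyl, whereas the distal alkene is deactivated by bromine and would have to form a quaternary centre. The acetyl group is the stand-in for the C2 oxygen and the 1-bromoethenyl group is the handle for the side chain.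

Step 5
Reactants: 10 (1R,5S,6R)-6-acetyl-5-(1-bromoethenyl)-2-methylcyclohex-2-en-1-yl (2Z)-2-methylbut-2-enoate
Product: 12 (1R,2R,3R,4S,6R)-3-(acetyloxy)-4-(1-bromoethenyl)-1-methyl-7-oxabicyclo[4.1.0]heptan-2-yl (2Z)-2-methylbut-2-enoate, via epoxy ketone 11 (not isolated)
Conditions: mCPBA (excess), NaHCO3, CH2Cl2, 0 °C → 40 °C
Reagents that add atoms: mCPBA (3-chloroperoxybenzoic acid), OOC(=O)c1cccc(Cl)c1
Why: The electron-rich trisubstituted C4=C5 bond should be epoxidized first, anti to the pseudoaxial allylic angelate at C3 (steric control by an allylic ester); the peracid then effects Baeyer–Villiger oxidation of the methyl ketone, in which the secondary ring carbon C2 migrates in preference to methyl with retention, while the alkenyl bromide and the conjugated angelate are too electron-poor to be epoxidized.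

Step 6
Reactants: 12 (1R,2R,3R,4S,6R)-3-(acetyloxy)-4-(1-bromoethenyl)-1-methyl-7-oxabicyclo[4.1.0]heptan-2-yl (2Z)-2-methylbut-2-enoate
Product: 13 (1R,2R,3R,4S,6R)-4-(1-bromoethenyl)-3-hydroxy-1-methyl-7-oxabicyclo[4.1.0]heptan-2-yl (2Z)-2-methylbut-2-enoate
Conditions: iBu2AlH (2.2 equiv), CH2Cl2, −78 °C; MeOH, then aq. KNaC4H4O6 (sodium potassium tartrate)
Reagents that add atoms: none
Why: The unhindered acetate should be reduced by iBu2AlH much faster than the α-branched, conjugated angelate (chemoselective reductive deacylation), and the aluminium alkoxide formed at −78 °C is not basic enough to trigger 1,2-acyl migration from O-3 before the cold, near-neutral quench.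

Step 7
Reactants: 13 (1R,2R,3R,4S,6R)-4-(1-bromoethenyl)-3-hydroxy-1-methyl-7-oxabicyclo[4.1.0]heptan-2-yl (2Z)-2-methylbut-2-enoate
Product: 14 (1R,2R,3R,4S,6R)-4-(1-bromoethenyl)-1-methyl-3-[(triethylsilyl)oxy]-7-oxabicyclo[4.1.0]heptan-2-yl (2Z)-2-methylbut-2-enoate
Conditions: Et3SiCl, imidazole, CH2Cl2, 0 °C
Reagents that add atoms: chlorotriethylsilane (Et3SiCl), CC[Si](Cl)(CC)CC
Why: Silylation of the equatorial secondary alcohol under weakly basic imidazole conditions should not promote acyl migration, and the triethylsilyl ether masks O-2 until the last step.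

Step 8
Reactants: 15 4-methylpent-3-en-1-ol
Product: 16 4-methylpent-3-enal
Conditions: Dess–Martin periodinane, NaHCO3, CH2Cl2, 0 °C; used directly
Reagents that add atoms: none
Why: Dess–Martin oxidation under buffered, non-basic conditions should give the β,γ-unsaturated aldehyde without migration of the double bond into conjugation.

Step 9
Reactants: 14 (1R,2R,3R,4S,6R)-4-(1-bromoethenyl)-1-methyl-3-[(triethylsilyl)oxy]-7-oxabicyclo[4.1.0]heptan-2-yl (2Z)-2-methylbut-2-enoate; 16 4-methylpent-3-enal
Product: 17 (1R,2R,3R,4R,6R)-4-[(3S)-3-hydroxy-6-methylhepta-1,5-dien-2-yl]-1-methyl-3-[(triethylsilyl)oxy]-7-oxabicyclo[4.1.0]heptan-2-yl (2Z)-2-methylbut-2-enoate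
Conditions: CrCl2, NiCl2 (cat.), N-{2-[(4R)-4-isopropyl-4,5-dihydro-1,3-oxazol-2-yl]-6-methylphenyl}methanesulfonamide, Et3N, THF, rt
Reagents that add atoms: none
Why: In this asymmetric Nozaki–Hiyama–Kishi coupling, nickel activates the alkenyl bromide and passes the alkenyl group to chromium, which adds only to the aldehyde and tolerates the esters, the epoxide and the silyl ether; the chiral sulfonamide ligand on chromium controls the aldehyde face and so sets C8.

Step 10
Reactants: 17 (1R,2R,3R,4R,6R)-4-[(3S)-3-hydroxy-6-methylhepta-1,5-dien-2-yl]-1-methyl-3-[(triethylsilyl)oxy]-7-oxabicyclo[4.1.0]heptan-2-yl (2Z)-2-methylbut-2-enoate; 7 angelic anhydride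
Product: 18 (1R,2R,3R,4R,6R)-1-methyl-4-{(3S)-6-methyl-3-[(2Z)-2-methylbut-2-enoyloxy]hepta-1,5-dien-2-yl}-3-[(triethylsilyl)oxy]-7-oxabicyclo[4.1.0]heptan-2-yl (2Z)-2-methylbut-2-enoate
Conditions: LiN(SiMe3)2, THF, −78 °C; then 7, −78 → −20 °C
Reagents that add atoms: none
Why: Acylation of the lithium alkoxide with angelic anhydride at low temperature (stereoconservative angeloylation) avoids the nucleophilic catalysts and heat that isomerize angelates to tiglates; C8 is not touched.

Step 11
Reactants: 18 (1R,2R,3R,4R,6R)-1-methyl-4-{(3S)-6-methyl-3-[(2Z)-2-methylbut-2-enoyloxy]hepta-1,5-dien-2-yl}-3-[(triethylsilyl)oxy]-7-oxabicyclo[4.1.0]heptan-2-yl (2Z)-2-methylbut-2-enoate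
Product: 19 (1R,2R,3R,4R,6R)-4-{(3S)-4-[(2R)-3,3-dimethyloxiran-2-yl]-3-[(2Z)-2-methylbut-2-enoyloxy]but-1-en-2-yl}-1-methyl-3-[(triethylsilyl)oxy]-7-oxabicyclo[4.1.0]heptan-2-yl (2Z)-2-methylbut-2-enoate
Conditions: D-fructose-derived Shi ketone, Oxone (2KHSO5·KHSO4·K2SO4), K2CO3, Bu4NHSO4, MeCN/(MeO)2CH2/aq. Na2B4O7 buffer (pH 10.5), 0 °C
Reagents that add atoms: potassium peroxymonosulfate (KHSO5, the active salt of Oxone), [K+].[O-]S(=O)(=O)OO
Why: In the Shi asymmetric epoxidation the dioxirane of the D-fructose-derived ketone should epoxidize the only electron-rich trisubstituted alkene through the spiro transition state, which is expected to give the (R) configuration at C10; the 1,1-disubstituted alkene next to the allylic ester and the conjugated angelate double bonds should react much more slowly.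

Step 12
Reactants: 19 (1R,2R,3R,4R,6R)-4-{(3S)-4-[(2R)-3,3-dimethyloxiran-2-yl]-3-[(2Z)-2-methylbut-2-enoyloxy]but-1-en-2-yl}-1-methyl-3-[(triethylsilyl)oxy]-7-oxabicyclo[4.1.0]heptan-2-yl (2Z)-2-methylbut-2-enoate
Product: 20 (1R,2R,3R,4R,6R)-4-{(3S)-4-[(2R)-3,3-dimethyloxiran-2-yl]-3-[(2Z)-2-methylbut-2-enoyloxy]but-1-en-2-yl}-3-hydroxy-1-methyl-7-oxabicyclo[4.1.0]heptan-2-yl (2Z)-2-methylbut-2-enoate (CNP0296086.5)
Conditions: Et3N·3HF, THF, 0 °C → rt
Reagents that add atoms: none
Why: Fluoride cleavage of the triethylsilyl ether under slightly acidic, non-basic conditions should free the C2 hydroxyl without opening the epoxides and without the base-induced angelate migration between O-3 and O-2.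

**Compound list**

1 | acrolein (prop-2-enal) | C=CC=O | starting material
2 | 2,3-dibromopropanal | O=CC(Br)CBr | intermediate
3 | 2-bromoprop-2-enal (2-bromoacrolein) | C=C(Br)C=O | intermediate
4 | 1-(triphenylphosphoranylidene)propan-2-one | CC(=O)C=P(c1ccccc1)(c1ccccc1)c1ccccc1 | starting material
5 | (3E)-5-bromohexa-3,5-dien-2-one | CC(=O)/C=C/C(Br)=C | intermediate
6 | tiglaldehyde, (2E)-2-methylbut-2-enal | C/C=C(\C)C=O | starting material
7 | angelic anhydride, (2Z)-2-methylbut-2-enoic anhydride | C/C=C(/C)C(=O)OC(=O)/C(C)=C\C | starting material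
8 | potassium (1E)-2-methylbuta-1,3-dien-1-olate | C=C/C(C)=C/[O-].[K+] | intermediate
9 | (1E)-2-methylbuta-1,3-dien-1-yl (2Z)-2-methylbut-2-enoate | C=C/C(C)=C/OC(=O)/C(C)=C\C | intermediate
10 | (1R,5S,6R)-6-acetyl-5-(1-bromoethenyl)-2-methylcyclohex-2-en-1-yl (2Z)-2-methylbut-2-enoate | C=C(Br)[C@H]1CC=C(C)[C@H](OC(=O)/C(C)=C\C)[C@@H]1C(C)=O | intermediate
11 | (1R,2R,3R,4S,6R)-3-acetyl-4-(1-bromoethenyl)-1-methyl-7-oxabicyclo[4.1.0]heptan-2-yl (2Z)-2-methylbut-2-enoate | C=C(Br)[C@H]1C[C@H]2O[C@@]2(C)[C@H](OC(=O)/C(C)=C\C)[C@@H]1C(C)=O | intermediate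
12 | (1R,2R,3R,4S,6R)-3-(acetyloxy)-4-(1-bromoethenyl)-1-methyl-7-oxabicyclo[4.1.0]heptan-2-yl (2Z)-2-methylbut-2-enoate | C=C(Br)[C@H]1C[C@H]2O[C@@]2(C)[C@H](OC(=O)/C(C)=C\C)[C@@H]1OC(C)=O | intermediate
13 | (1R,2R,3R,4S,6R)-4-(1-bromoethenyl)-3-hydroxy-1-methyl-7-oxabicyclo[4.1.0]heptan-2-yl (2Z)-2-methylbut-2-enoate | C=C(Br)[C@H]1C[C@H]2O[C@@]2(C)[C@H](OC(=O)/C(C)=C\C)[C@@H]1O | intermediate
14 | (1R,2R,3R,4S,6R)-4-(1-bromoethenyl)-1-methyl-3-[(triethylsilyl)oxy]-7-oxabicyclo[4.1.0]heptan-2-yl (2Z)-2-methylbut-2-enoate | C=C(Br)[C@H]1C[C@H]2O[C@@]2(C)[C@H](OC(=O)/C(C)=C\C)[C@@H]1O[Si](CC)(CC)CC | intermediate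
15 | 4-methylpent-3-en-1-ol | CC(C)=CCCO | starting material
16 | 4-methylpent-3-enal | CC(C)=CCC=O | intermediate
17 | (1R,2R,3R,4R,6R)-4-[(3S)-3-hydroxy-6-methylhepta-1,5-dien-2-yl]-1-methyl-3-[(triethylsilyl)oxy]-7-oxabicyclo[4.1.0]heptan-2-yl (2Z)-2-methylbut-2-enoate | C=C([C@H](CC=C(C)C)O)[C@H]1C[C@H]2O[C@@]2(C)[C@H](OC(=O)/C(C)=C\C)[C@@H]1O[Si](CC)(CC)CC | intermediate
18 | (1R,2R,3R,4R,6R)-1-methyl-4-{(3S)-6-methyl-3-[(2Z)-2-methylbut-2-enoyloxy]hepta-1,5-dien-2-yl}-3-[(triethylsilyl)oxy]-7-oxabicyclo[4.1.0]heptan-2-yl (2Z)-2-methylbut-2-enoate | C=C([C@H](CC=C(C)C)OC(=O)/C(C)=C\C)[C@H]1C[C@H]2O[C@@]2(C)[C@H](OC(=O)/C(C)=C\C)[C@@H]1O[Si](CC)(CC)CC | intermediate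
19 | (1R,2R,3R,4R,6R)-4-{(3S)-4-[(2R)-3,3-dimethyloxiran-2-yl]-3-[(2Z)-2-methylbut-2-enoyloxy]but-1-en-2-yl}-1-methyl-3-[(triethylsilyl)oxy]-7-oxabicyclo[4.1.0]heptan-2-yl (2Z)-2-methylbut-2-enoate | C=C([C@H](C[C@H]1OC1(C)C)OC(=O)/C(C)=C\C)[C@H]1C[C@H]2O[C@@]2(C)[C@H](OC(=O)/C(C)=C\C)[C@@H]1O[Si](CC)(CC)CC | intermediate
20 | (1R,2R,3R,4R,6R)-4-{(3S)-4-[(2R)-3,3-dimethyloxiran-2-yl]-3-[(2Z)-2-methylbut-2-enoyloxy]but-1-en-2-yl}-3-hydroxy-1-methyl-7-oxabicyclo[4.1.0]heptan-2-yl (2Z)-2-methylbut-2-enoate (CNP0296086.5) | C=C([C@H](C[C@H]1OC1(C)C)OC(=O)/C(C)=C\C)[C@H]1C[C@H]2O[C@@]2(C)[C@H](OC(=O)/C(C)=C\C)[C@@H]1O | target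

**Step count and risks**

Total step count: 12. Longest linear sequence: 10 steps (steps 1, 2, 4, 5, 6, 7, 9, 10, 11, 12).

Step 4. What may go wrong: the moderately electron-rich acyloxy diene may add too slowly to the β-substituted enone, the 2-methyl group may erode the regiochemical preference, enantiofacial discrimination may be low, or acid may strip the allylic angelate from the adduct. The fallback sets out from 3 and comes back at 10. Wittig reaction of 3 with (triphenylphosphoranylidene)acetaldehyde would give (2E)-4-bromopenta-2,4-dienal F1. Its iminium-catalysed Diels–Alder reaction with 9, using (5S)-5-benzyl-2,2,3-trimethylimidazolidin-4-one hydrochloride in aqueous acetonitrile, is expected to add the diene endo to the Si face of the formyl-bearing carbon and give the 6-formyl analogue of 10 F2. Methyl addition with MeMgBr/CeCl3 at −78 °C would give the 6-(1-hydroxyethyl) analogue of 10 F3 (both carbinol epimers), and Dess–Martin oxidation would deliver 10.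

Step 9. What may go wrong: poor facial control at the aldehyde, giving both C8 epimers, or slow activation of the hindered 1,1-disubstituted alkenyl bromide. The fallback sets out from 14 and 16 and comes back at 17. The coupling run with CrCl2 and catalytic NiCl2 in DMSO without a chiral ligand would give 17 together with the C8 epimer of 17 F4. Dess–Martin oxidation of the mixture would converge both on the C8 ketone (enone) of 17 F5. Reduction with catecholborane and the (R)-configured 2-methyl-CBS oxazaborolidine, the alkenyl group acting as the large substituent, should return 17 as the (S)-alcohol.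

Step 6. What may go wrong: competing reduction of the angelate, or migration of the angeloyl group from O-3 to the freed O-2 during work-up. The fallback sets out from 6 and 5 and comes back at 14. Acylation of dienolate 8 (from 6 and KOtBu) with acetic anhydride would give (1E)-2-methylbuta-1,3-dien-1-yl acetate F6. The same catalysed cycloaddition with 5 would give the acetate analogue of 10 F7. mCPBA would give, through the acetate analogue of 11 F8, the epoxy diacetate F9. K2CO3 in methanol would remove both acetates with no selectivity required and give the cis-2,3-diol F10. Et3SiCl and imidazole should silylate the equatorial, less hindered C2 hydroxyl to give the C2 triethylsilyl ether with free C3 hydroxyl F11. Acylation of the remaining pseudoaxial C3 hydroxyl with 7 (LiN(SiMe3)2, THF, −78 °C) would give 14.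

Further compounds
F1 | step 4 | (2E)-4-bromopenta-2,4-dienal | C=C(Br)/C=C/C=O
F2 | step 4 | (1R,5S,6R)-5-(1-bromoethenyl)-6-formyl-2-methylcyclohex-2-en-1-yl (2Z)-2-methylbut-2-enoate | C=C(Br)[C@H]1CC=C(C)[C@H](OC(=O)/C(C)=C\C)[C@@H]1C=O
F3 | step 4 | 6-(1-hydroxyethyl) analogue of 10, both carbinol epimers | C=C(Br)[C@H]1CC=C(C)[C@H](OC(=O)/C(C)=C\C)[C@@H]1C(C)O
F4 | step 9 | C8 epimer of 17, (3R)-3-hydroxy side chain | C=C([C@@H](CC=C(C)C)O)[C@H]1C[C@H]2O[C@@]2(C)[C@H](OC(=O)/C(C)=C\C)[C@@H]1O[Si](CC)(CC)CC
F5 | step 9 | (1R,2R,3R,4R,6R)-1-methyl-4-(6-methyl-3-oxohepta-1,5-dien-2-yl)-3-[(triethylsilyl)oxy]-7-oxabicyclo[4.1.0]heptan-2-yl (2Z)-2-methylbut-2-enoate | C=C(C(=O)CC=C(C)C)[C@H]1C[C@H]2O[C@@]2(C)[C@H](OC(=O)/C(C)=C\C)[C@@H]1O[Si](CC)(CC)CC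
F6 | step 6 | (1E)-2-methylbuta-1,3-dien-1-yl acetate | C=C/C(C)=C/OC(C)=O
F7 | step 6 | (1R,5S,6R)-6-acetyl-5-(1-bromoethenyl)-2-methylcyclohex-2-en-1-yl acetate | C=C(Br)[C@H]1CC=C(C)[C@H](OC(C)=O)[C@@H]1C(C)=O
F8 | step 6 | (1R,2R,3R,4S,6R)-3-acetyl-4-(1-bromoethenyl)-1-methyl-7-oxabicyclo[4.1.0]heptan-2-yl acetate | C=C(Br)[C@H]1C[C@H]2O[C@@]2(C)[C@H](OC(C)=O)[C@@H]1C(C)=O
F9 | step 6 | (1R,2R,3R,4S,6R)-4-(1-bromoethenyl)-1-methyl-7-oxabicyclo[4.1.0]heptane-2,3-diyl diacetate | C=C(Br)[C@H]1C[C@H]2O[C@@]2(C)[C@H](OC(C)=O)[C@@H]1OC(C)=O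
F10 | step 6 | (1S,2R,3R,4S,6R)-4-(1-bromoethenyl)-1-methyl-7-oxabicyclo[4.1.0]heptane-2,3-diol | C=C(Br)[C@H]1C[C@H]2O[C@@]2(C)[C@H](O)[C@@H]1O
F11 | step 6 | (1S,2R,3R,4S,6R)-4-(1-bromoethenyl)-1-methyl-3-[(triethylsilyl)oxy]-7-oxabicyclo[4.1.0]heptan-2-ol | C=C(Br)[C@H]1C[C@H]2O[C@@]2(C)[C@H](O)[C@@H]1O[Si](CC)(CC)CC
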